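## Structural features

The target, C26H36O4, is a 20-membered macrocycle in which two benzene rings are joined once through an ether oxygen and once through an unbranched chain of fourteen methylene groups. The ring atoms are the chain carbons C1 to C14, B6, B1, the oxygen, A5, A4 and A3. Ring A is 1,3,5-trisubstituted (hydroxyl at A1, chain carbon C14 at A3, ether oxygen at A5). Ring B carries the ether oxygen at B1, hydroxyls at B2 and B4 and chain carbon C1 at B6, so B1 is flanked by two ortho substituents. There is no stereocentre and no other stereogenic element, so no two stereocentres stand next to each other and nothing has to be controlled in that respect. The fragile groups are the three free phenols: ring B is a 1,2,4-trioxygenated arene (B1 and B4 para) that oxidises easily to a quinone once unmasked, and all three would interfere with carbanion chemistry, so they are carried as methyl ethers to the last step. The real difficulty is the entropically unfavourable closure of a large ring through a featureless polymethylene chain, together with the hindered B1–O–A5 ether. The key step exploits the fact that both chain ends, C1 on B6 and C14 on A3, are benzylic: each can be the inner carbon of an arylacetylene grown from an aryl aldehyde, C2 and C13 then become acetylide nucleophiles, and C3 to C12 is a symmetrical commercial ten-carbon dielectrophile.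

## Logic of the disconnections

From 13 to 12: the three phenolic O–H bonds are replaced by O–CH3 bonds. Free phenols would be deprotonated and O-alkylated in the ring-forming chemistry, and ring B oxidises easily once free. The gain is a robust, neutral macrocycle. The forward step must cleave three methyl ethers without touching the diaryl ether, which a boron Lewis acid that attacks only O–CH3 groups can do.

From 12 to 11: the single bonds C1–C2 and C13–C14 are raised to triple bonds. No bond is cut, but two inert benzylic positions become alkyne carbons whose neighbours C2 and C13 can carry negative charge. The forward step must add eight hydrogens under neutral conditions without hydrogenolysis of aryl–oxygen bonds.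

From 11 to 6 and 7: the bonds C2–C3 and C12–C13 are cut, with negative charge on the alkyne carbons (as in 8) and positive charge on the two ends of 7. The macrocycle falls apart into a small rigid diaryl ether and a commercial chain. The forward step must achieve two SN2 alkylations in one operation, the second (through 9 or 10) intramolecular, and therefore needs high dilution.

From 6 to 4 and 5: the triple bonds C1≡C2 and C13≡C14 are cut, C2 and C13 coming from 5 as one-carbon units. Both ethynyl groups trace back to formyl groups, one of which also activates the ether-forming step. The forward step must homologate two non-enolisable aldehydes under mild base.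

From 4 to 2 and 3: the B1–O bond is cut. B1 is the electrophilic carbon because a halogen can be placed there by direct substitution and the neighbouring formyl group activates it; the A5 oxygen is the nucleophile. The gain is two monocyclic benzaldehydes. The forward step must couple at a doubly ortho-substituted carbon in the presence of two aldehydes.

From 2 to 1: the B1–Br bond is cut. The position is para to one methoxy group and ortho to the other, so electrophilic substitution should deliver it. The forward step must stop at monobromination.

## Other disconnections considered

Alternative 1: Ring A is taken apart instead of the chain. The cut removes A3–A4, A1–A6, A4–A5 and A1–A2 and leads to 1-diazo-17-[2-(ethynyloxy)-3,5-dimethoxyphenyl]-3-methylideneheptadecan-2-one A1. In the forward step, irradiation would trigger a Wolff rearrangement (vinyl migration, A3–A4); the ketene C=C bond so formed would add across the tethered ynol ether ([2+2], A1–A6 and A4–A5); on heating the four-membered ring would open and reclose in a six-electron electrocyclisation (A1–A2). Tautomerisation would give the ring B dimethyl ether A2, with ring A and the macrocycle formed together.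
- In favour: the 1,3,5 pattern of ring A follows from the polarity of the ynol ether, four bonds and two rings arise in one operation, no hindered aryl–oxygen coupling is needed, and A2 has the ring A phenol free and only two methyl ethers left. On bond economy of the key step and on the simplicity of the end game this alternative is the equal or the better of the chosen plan.
- Against: the ketene is transient and must find an alkyne fourteen carbons away. At the dilution a 20-membered closure needs, ketene dimerisation, capture by adventitious nucleophiles and side reactions of the carbene precursor can compete, whereas the acetylides of the chosen plan persist until they meet the iodide. Aryl ethynyl ethers are thermally and hydrolytically delicate. A1 also needs a long linear build-up (chain attachment to ring B, ynol ether formation, α-methylene diazoketone).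
- Comparison: both plans end with a BBr3 demethylation. Mechanistically the chosen plan replaces a pericyclic cascade in macrocyclic mode by two SN2 displacements of established scope. In step count the alternative would be expected to be roughly twice as long.

Alternative 2: The ether bond B1–O is cut and used for ring closure. The precursor is 4-fluoro-5-[14-(3,5-dihydroxyphenyl)tetradecyl]benzene-1,3-dicarbaldehyde A3, whose fluoride at B1 is activated by formyl groups at B2 (ortho) and B4 (para). In the forward step K2CO3 in a dipolar aprotic solvent at high dilution would generate the resorcinol phenoxide, which would displace fluoride by addition–elimination and close the ring to the diformyl diaryl ether A4. A twofold Dakin oxidation would then give 13 directly.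
- In favour: the closure is unimolecular from the start, so dilution costs no rate, unlike the bimolecular first alkylation of the chosen plan. The 5-alkylresorcinol is symmetrical, so either oxygen gives the same ring. The hindered B1–O bond forms under strong electronic activation, and no protecting group has to be removed. On the macrocyclisation itself and on protecting-group count this alternative is the better.
- Against: the Dakin oxidation must succeed twice on one ring. Each formyl group deactivates the aryl migration needed at the other, so oxidation to carboxylic acids competes, and the peroxide meets a free resorcinol-type ring A and, after the first oxidation, an easily oxidised hydroquinone-type ring B. A3 needs two separate aryl–chain C–C couplings with the dialdehyde masked.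
- Comparison: a better ring-closing reaction, but a riskier functional-group end game and a clearly longer precursor synthesis than the six steps planned here.

Alternative 3: Ring B is absent when the macrocycle is closed. The cut is the B1–B6 bond, made as a C=C bond, and B4 and B5 are added afterwards. The precursor is diethyl {1-[3-methoxy-5-(15-oxopentadecyl)phenoxy]-2-oxopropyl}phosphonate A5. In the forward step an intramolecular Horner–Wadsworth–Emmons reaction (LiCl, amine base, high dilution) would give the 20-membered (Z)-α-aryloxy enone A6, whose acetyl group supplies B2 and B3. Ring B would then be completed by conjugate addition of a malonate at B6, Claisen closure of B3 onto the ester carbon (B4), decarboxylation at B5, dehydrogenative aromatisation and cleavage of the one methyl ether.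
- In favour: the intramolecular olefination is among the most dependable macrocycle-forming reactions and is unimolecular. The B1–O bond is made early by simple O-alkylation of a phenol, so no hindered aryl ether coupling is needed, and only one methyl ether remains. On these points the alternative is the equal or the better.
- Against: A6 is a poor Michael acceptor (β-alkyl, α-oxygen donor). The annulation passes through sp3 centres at B1, B5 and B6 as diastereomer mixtures inside the macrocycle. The aromatisation must not expel the aryloxy group at B1. Four to five operations follow the ring closure, against two in the chosen plan, and the fifteen-carbon functionalised chain must first be attached to ring A.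
- Comparison: the chosen plan keeps both arenes intact throughout and trades the safer olefination for a riskier alkylative closure; in step count it is markedly shorter.

Key step: step 4

Remark on the chemistry: the three phenols are carried as methyl ethers because both aromatic building blocks are commercial in that form. Benzyl ethers would merge the last two steps but would cost an extra, statistical mono-benzylation at the start. Compounds 1, 3, 5 and 7 are taken to be commercial.

## Steps

Step 1
Reactants: 1 3,5-dimethoxybenzaldehyde
Product: 2 2-bromo-3,5-dimethoxybenzaldehyde
Conditions: NBS (1.05 equiv), MeCN, 0 °C to rt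
Reagents that add atoms: N-bromosuccinimide, O=C1CCC(=O)N1Br
Why: Electrophilic aromatic bromination; C2 (equivalent to C6) is para to one methoxy group and ortho to the other and is less crowded than C4 between the two methoxy groups, so monobromination next to the formyl group is expected, and one equivalent of reagent limits 2,6-dibromination.

Step 2
Reactants: 2 2-bromo-3,5-dimethoxybenzaldehyde; 3 3-hydroxy-5-methoxybenzaldehyde
Product: 4 2-(3-formyl-5-methoxyphenoxy)-3,5-dimethoxybenzaldehyde
Conditions: CuI (10 mol %), picolinic acid (20 mol %), K3PO4 (2 equiv), DMSO, 90 °C
Reagents that add atoms: none
Why: Ullmann-type diaryl ether synthesis with catalytic monovalent copper (CuI); the ortho-formyl group lowers the electron density at the C–Br carbon and can pre-coordinate copper, which compensates for the two methoxy donors and the double ortho substitution, and the picolinate ligand is suited to hindered partners. Neither aldehyde has α-hydrogens, so anhydrous phosphate should leave both intact.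

Step 3
Reactants: 4 2-(3-formyl-5-methoxyphenoxy)-3,5-dimethoxybenzaldehyde; 5 dimethyl (1-diazo-2-oxopropyl)phosphonate
Product: 6 1-ethynyl-2-(3-ethynyl-5-methoxyphenoxy)-3,5-dimethoxybenzene
Conditions: 5 (2.6 equiv), K2CO3 (4 equiv), MeOH/THF, 0 °C to rt
Reagents that add atoms: none
Why: Twofold Ohira–Bestmann alkynylation (Seyferth–Gilbert homologation): methanolysis of 5 releases the anion of dimethyl (diazomethyl)phosphonate, which olefinates each aldehyde to a diazoalkene that loses N2 and rearranges by 1,2-hydrogen shift to the terminal alkyne, so that C2 and C13 both come from 5. Non-enolisable aromatic aldehydes are ideal substrates and the mild carbonate base spares all ethers.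

Step 4
Reactants: 6 1-ethynyl-2-(3-ethynyl-5-methoxyphenoxy)-3,5-dimethoxybenzene; 7 1,10-diiododecane
Product: 11 tri-O-methyl macrocyclic 1,13-diyne (20-membered ring), via dilithium bis-acetylide 8 (not isolated), via C2-alkylated lithium acetylide 9 (not isolated), via C13-alkylated lithium acetylide 10 (not isolated)
Conditions: n-BuLi (2.05 equiv), THF, −78 to 0 °C, then DMPU; this solution and 7 (1.0 equiv, THF) added simultaneously over 12 h to THF/DMPU (5:1), 50 °C, final ca. 0.003 M; then 12 h at 50 °C
Reagents that add atoms: none
Why: Deprotonation of both ethynyl groups of 6 by n-BuLi gives 8; in THF containing DMPU, which breaks up acetylide aggregates, one acetylide carbon displaces iodide from 7 in an intermolecular SN2 reaction (bond C2–C3 or C12–C13, giving 9 or 10), and the remaining acetylide then attacks the CH2–I end of the tethered chain to form the second bond. The closest known reaction type is the alkylation of lithium acetylides by primary iodides, which in its double form with α,ω-dihalides is a classical entry to macrocyclic diynes. The only ring formed is closed in a 20-exo-tet intramolecular SN2 displacement, and no stereocentre is created, so no stereocontrol is required. The selectivity needed is ring closure over chain growth: 9 and 10 must cyclise faster than they meet a further molecule of 7 or 8, which is secured by keeping all reactive species at millimolar stationary concentration through slow simultaneous addition and by the substrate itself, whose two arylethynyl spokes are rigid and fixed on the diaryl ether so that only the ten methylene groups have to fold. No regiochemical question arises because 7 is symmetrical and 9 and 10 converge on the same ring. Elimination of HI is not expected to compete, because acetylides are far better nucleophiles than bases towards unbranched primary iodides, and the gentle heating compensates for the slowness of the bimolecular first alkylation at this dilution.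

Step 5
Reactants: 11 tri-O-methyl macrocyclic 1,13-diyne
Product: 12 A1,B2,B4-tri-O-methyl ether of the target (saturated 20-membered macrocycle)
Conditions: H2 (1 atm), Pd/C (10 wt % palladium on carbon), EtOAc, rt
Reagents that add atoms: none
Why: Heterogeneous catalytic hydrogenation adds four equivalents of H2 across the two triple bonds; aryl methyl ethers, the diaryl ether and the benzylic C–C bonds are inert under these neutral conditions, and no stereocentre is formed.

Step 6
Reactants: 12 A1,B2,B4-tri-O-methyl ether of the target
Product: 13 CNP0173380.0 (20-membered triphenol: hydroxyls at A1, B2 and B4)
Conditions: BBr3 (6 equiv), CH2Cl2, −78 °C to rt; then degassed MeOH and H2O, 0 °C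
Reagents that add atoms: none
Why: Lewis acid mediated cleavage of aryl methyl ethers: boron coordinates each methoxy oxygen and bromide attacks the methyl carbon in an SN2 step, the aryloxyboranes being hydrolysed on work-up; the diaryl ether has no sp3 carbon on oxygen and is not cleaved. Air is excluded during work-up because the free 1,2,4-trioxygenated ring B is prone to oxidation.

## Compound list

1 | 3,5-dimethoxybenzaldehyde | COc1cc(OC)cc(C=O)c1 | starting material
2 | 2-bromo-3,5-dimethoxybenzaldehyde | COc1cc(OC)c(Br)c(C=O)c1 | intermediate
3 | 3-hydroxy-5-methoxybenzaldehyde | COc1cc(O)cc(C=O)c1 | starting material
4 | 2-(3-formyl-5-methoxyphenoxy)-3,5-dimethoxybenzaldehyde | O=Cc1cc(OC)cc(c1)Oc1c(OC)cc(OC)cc1C=O | intermediate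
5 | dimethyl (1-diazo-2-oxopropyl)phosphonate | CC(=O)C(=[N+]=[N-])P(=O)(OC)OC | starting material
6 | 1-ethynyl-2-(3-ethynyl-5-methoxyphenoxy)-3,5-dimethoxybenzene | C#Cc1cc(OC)cc(c1)Oc1c(OC)cc(OC)cc1C#C | intermediate
7 | 1,10-diiododecane | ICCCCCCCCCCI | starting material
8 | dilithium bis-acetylide of 6 (both ethynyl C–H replaced by C–Li) | [Li]C#Cc1cc(OC)cc(c1)Oc1c(OC)cc(OC)cc1C#C[Li] | intermediate
9 | C2-alkylated lithium acetylide: lithium {3-[2-(12-iodododec-1-yn-1-yl)-4,6-dimethoxyphenoxy]-5-methoxyphenyl}ethynide | [Li]C#Cc1cc(OC)cc(c1)Oc1c(OC)cc(OC)cc1C#CCCCCCCCCCCI | intermediate
10 | C13-alkylated lithium acetylide: lithium {2-[3-(12-iodododec-1-yn-1-yl)-5-methoxyphenoxy]-3,5-dimethoxyphenyl}ethynide | ICCCCCCCCCCC#Cc1cc(OC)cc(c1)Oc1c(OC)cc(OC)cc1C#C[Li] | intermediate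
11 | tri-O-methyl macrocyclic 1,13-diyne: 20-membered ring with triple bonds C1≡C2 and C13≡C14, methoxy groups at A1, B2 and B4 | COc1cc2cc(c1)Oc1c(OC)cc(OC)cc1C#CCCCCCCCCCCC#C2 | intermediate
12 | A1,B2,B4-tri-O-methyl ether of the target: saturated 20-membered macrocycle with a tetradecamethylene chain | COc1cc2cc(c1)Oc1c(OC)cc(OC)cc1CCCCCCCCCCCCCC2 | intermediate
13 | CNP0173380.0: 20-membered diaryl ether with hydroxyls at A1, B2 and B4 and a tetradecamethylene chain from B6 to A3 | Oc1cc2cc(c1)Oc1c(O)cc(O)cc1CCCCCCCCCCCCCC2 | target

## Step count and risk assessment

Total step count: 6. Longest linear sequence: 6 steps (1 to 2 to 4 to 6 to 11 to 12 to 13). Steps 1, 5 and 6 are routine transformations.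

Step 4 (key step). Chain growth to linear and cyclic oligomers is the most likely failure. The first alkylation is bimolecular and therefore slow at the dilution that the ring closure needs, so reactive chain ends may accumulate and meet each other before they cyclise. The fallback separates the two events and sets out from 6. About one equivalent of n-BuLi is used and the resulting acetylide mixture is added to a large excess of 7 in THF/DMPU at ordinary concentration. This should give the two regioisomeric mono-alkylated iodoalkynes, 2-(3-ethynyl-5-methoxyphenoxy)-1-(12-iodododec-1-yn-1-yl)-3,5-dimethoxybenzene F1 and 1-ethynyl-2-[3-(12-iodododec-1-yn-1-yl)-5-methoxyphenoxy]-3,5-dimethoxybenzene F2, beside recovered 6 and excess 7, which are recycled. F1 and F2 need not be separated because both close to the same ring. Deprotonation of the mixture with LiN(SiMe3)2 in dilute THF/DMPU at −78 °C and warming to 50 °C should then close the ring in a purely unimolecular SN2 alkylation, whose rate does not fall on dilution. The fallback comes back to the route at 11.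

Step 2. Slow oxidative addition at the doubly ortho-substituted, electron-rich C–Br carbon may let reductive loss of bromine or base-induced degradation of the aldehydes overtake ether formation. The fallback uses carboxylate assistance and sets out from 2. Oxidation with NaClO2 (NaH2PO4, 2-methylbut-2-ene, t-BuOH/H2O) should give 2-bromo-3,5-dimethoxybenzoic acid F3, in which the ortho-carboxylate strongly accelerates copper-mediated displacement of the bromide. Coupling with 3 (CuI, K2CO3, DMF, 100 °C) should give 2-(3-formyl-5-methoxyphenoxy)-3,5-dimethoxybenzoic acid F4. LiAlH4 in THF reduces the acid and the aldehyde to {2-[3-(hydroxymethyl)-5-methoxyphenoxy]-3,5-dimethoxyphenyl}methanol F5, and MnO2 in CH2Cl2 oxidises both benzylic alcohols, coming back to the route at 4.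

Step 3. Incomplete conversion is the most likely failure: the B6 aldehyde is more hindered and more electron-rich, so addition of the phosphonate anion may stall after the first alkynylation. The fallback is a Corey–Fuchs sequence and sets out from 4. CBr4 and PPh3 in CH2Cl2 at 0 °C should give 1-(2,2-dibromoethenyl)-2-[3-(2,2-dibromoethenyl)-5-methoxyphenoxy]-3,5-dimethoxybenzene F6. Excess n-BuLi in THF at −78 °C then effects elimination and lithium–bromine exchange to the bis-acetylide, and an aqueous quench comes back to the route at 6.

## Further compounds

F1 | step 4 | 2-(3-ethynyl-5-methoxyphenoxy)-1-(12-iodododec-1-yn-1-yl)-3,5-dimethoxybenzene | C#Cc1cc(OC)cc(c1)Oc1c(OC)cc(OC)cc1C#CCCCCCCCCCCI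
F2 | step 4 | 1-ethynyl-2-[3-(12-iodododec-1-yn-1-yl)-5-methoxyphenoxy]-3,5-dimethoxybenzene | ICCCCCCCCCCC#Cc1cc(OC)cc(c1)Oc1c(OC)cc(OC)cc1C#C
F3 | step 2 | 2-bromo-3,5-dimethoxybenzoic acid | COc1cc(OC)c(Br)c(C(=O)O)c1
F4 | step 2 | 2-(3-formyl-5-methoxyphenoxy)-3,5-dimethoxybenzoic acid | O=Cc1cc(OC)cc(c1)Oc1c(OC)cc(OC)cc1C(=O)O
F5 | step 2 | {2-[3-(hydroxymethyl)-5-methoxyphenoxy]-3,5-dimethoxyphenyl}methanol | OCc1cc(OC)cc(c1)Oc1c(OC)cc(OC)cc1CO
F6 | step 3 | 1-(2,2-dibromoethenyl)-2-[3-(2,2-dibromoethenyl)-5-methoxyphenoxy]-3,5-dimethoxybenzene | BrC(Br)=Cc1cc(OC)cc(c1)Oc1c(OC)cc(OC)cc1C=C(Br)Br
A1 | alternative 1 | 1-diazo-17-[2-(ethynyloxy)-3,5-dimethoxyphenyl]-3-methylideneheptadecan-2-one | C=C(CCCCCCCCCCCCCCc1cc(OC)cc(OC)c1OC#C)C(=O)C=[N+]=[N-]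
A2 | alternative 1 | ring B di-O-methyl ether of the target (B2 and B4 methoxy, A1 hydroxyl) | Oc1cc2cc(c1)Oc1c(OC)cc(OC)cc1CCCCCCCCCCCCCC2
A3 | alternative 2 | 4-fluoro-5-[14-(3,5-dihydroxyphenyl)tetradecyl]benzene-1,3-dicarbaldehyde | O=Cc1cc(C=O)c(F)c(c1)CCCCCCCCCCCCCCc1cc(O)cc(O)c1
A4 | alternative 2 | 20-membered diaryl ether with formyl groups at B2 and B4 and a hydroxyl at A1 | Oc1cc2cc(c1)Oc1c(C=O)cc(C=O)cc1CCCCCCCCCCCCCC2
A5 | alternative 3 | diethyl {1-[3-methoxy-5-(15-oxopentadecyl)phenoxy]-2-oxopropyl}phosphonate | CCOP(=O)(OCC)C(Oc1cc(OC)cc(CCCCCCCCCCCCCCC=O)c1)C(C)=O
A6 | alternative 3 | 20-membered (Z)-α-aryloxy enone (acetyl group on B1, double bond B1=B6, methoxy at A1) | COc1cc2cc(c1)O/C(C(C)=O)=C\CCCCCCCCCCCCCC2
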